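The flavone is cut at C4–C4a. Ring A bears oxygen at C8a and at C6 in a 1,4-relationship, and C7 and C8 between them carry methoxy groups. This is the substitution pattern of a symmetric 2,3-dimethoxy-1,4-benzoquinone, whose two equivalent CH carbons become C4a and C5. Alcohol 1 is oxidised to 3-(3,4-dimethoxyphenyl)propanal 2. Light then joins its formyl carbon to a ring CH of quinone 3, giving in one operation an acylhydroquinone with the complete carbon skeleton of the target and both ring A oxygens in their final places. Methylation of the free C6 hydroxyl and an aerobic palladium-catalysed dehydrogenative closure of ring C finish the route.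

Key step: step 2

Assumption: quinone 3 is taken as a purchased compound; the target is achiral, so no stereocentre has to be controlled.

Step 1
Reactants: 1 3-(3,4-dimethoxyphenyl)propan-1-ol
Product: 2 3-(3,4-dimethoxyphenyl)propanal
Conditions: TEMPO (10 mol %), PhI(OAc)2 (1.1 equiv), CH2Cl2, rt
Reagents that add atoms: none
Why: TEMPO-catalysed oxoammonium oxidation of a primary alcohol should stop at the aldehyde under these anhydrous, near-neutral conditions, which leave the dimethoxyarene and the benzylic methylene untouched.

Step 2
Reactants: 3 2,3-dimethoxy-1,4-benzoquinone; 2 3-(3,4-dimethoxyphenyl)propanal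
Product: 5 1-(2,5-dihydroxy-3,4-dimethoxyphenyl)-3-(3,4-dimethoxyphenyl)propan-1-one, via dienone tautomer 4 (not isolated)
Conditions: hν (blue LEDs, ca. 420–450 nm, Pyrex), degassed PhCF3, Ar, rt
Reagents that add atoms: none
Why: Visible light excites only quinone 3, whose n,π* triplet abstracts the formyl hydrogen of 2 to give a semiquinone and an acyl radical; these combine at the ring carbon next to the oxyl centre to give dienone 4, and enolisation restores aromaticity in acylhydroquinone 5, which holds the new C4–C4a bond (flavone numbering). The closest known reaction type is the photo-Friedel–Crafts acylation of 1,4-quinones with aldehydes (Klinger–Kolvenbach reaction), a radical coupling that links two carbons of electrophilic character without any Lewis acid. No ring is closed and no lasting stereocentre is formed, since the sp3 centre of 4 disappears on enolisation. The step needs mono-acylation at carbon and hydrogen abstraction at the formyl group instead of the benzylic CH2: the symmetry of 3 makes its two CH sites identical, product 5 is a hydroquinone that no longer abstracts hydrogen and is a poor reductant towards 3 because of its acyl group, and the electrophilic triplet prefers the weak, polarity-matched formyl C–H. The aldehyde is charged in modest surplus, which is recovered unchanged, and its primary-alkyl acyl radical should not lose CO at room temperature before it combines.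

Step 3
Reactants: 5 1-(2,5-dihydroxy-3,4-dimethoxyphenyl)-3-(3,4-dimethoxyphenyl)propan-1-one
Product: 6 1-(2-hydroxy-3,4,5-trimethoxyphenyl)-3-(3,4-dimethoxyphenyl)propan-1-one
Conditions: MeI (1.1 equiv), K2CO3 (1.1 equiv), acetone, Ar, rt
Reagents that add atoms: iodomethane, CI
Why: Williamson O-methylation under mild carbonate conditions should pick the free 5-hydroxyl (the future C6 oxygen), because the 2-hydroxyl is held in a hydrogen bond to the ketone and is flanked on both sides, the selectivity generally shown by 2,5-dihydroxyaryl ketones.

Step 4
Reactants: 6 1-(2-hydroxy-3,4,5-trimethoxyphenyl)-3-(3,4-dimethoxyphenyl)propan-1-one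
Product: 9 2-(3,4-dimethoxyphenyl)-6,7,8-trimethoxy-4H-chromen-4-one, via chalcone 7 (not isolated), via flavanone 8 (not isolated)
Conditions: Pd(OCOCF3)2 (10 mol %), 5-nitro-1,10-phenanthroline (20 mol %), O2 (1 atm), DMSO, 100 °C
Reagents that add atoms: none
Why: Aerobic α,β-dehydrogenation of the ketone by divalent palladium (palladium enolate, β-hydride elimination) should give 2'-hydroxychalcone 7, whose phenol closes ring C by a 6-endo oxa-Michael addition to racemic flavanone 8, and a second dehydrogenation of the same kind gives the flavone while O2 returns zerovalent palladium to the divalent state; this oxidative cyclisation is established for 2'-hydroxydihydrochalcones, and the transient stereocentre of 8 is lost in the product.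

Compound list
1 | 3-(3,4-dimethoxyphenyl)propan-1-ol | COc1ccc(CCCO)cc1OC | starting material
2 | 3-(3,4-dimethoxyphenyl)propanal | COc1ccc(CCC=O)cc1OC | intermediate
3 | 2,3-dimethoxy-1,4-benzoquinone (2,3-dimethoxycyclohexa-2,5-diene-1,4-dione) | COC1=C(OC)C(=O)C=CC1=O | starting material
4 | 6-[3-(3,4-dimethoxyphenyl)propanoyl]-4-hydroxy-2,3-dimethoxycyclohexa-2,4-dien-1-one (racemic, not isolated) | COC1=C(OC)C(=O)C(C(=O)CCc2ccc(OC)c(OC)c2)C=C1O | intermediate
5 | 1-(2,5-dihydroxy-3,4-dimethoxyphenyl)-3-(3,4-dimethoxyphenyl)propan-1-one | COc1ccc(CCC(=O)c2cc(O)c(OC)c(OC)c2O)cc1OC | intermediate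
6 | 1-(2-hydroxy-3,4,5-trimethoxyphenyl)-3-(3,4-dimethoxyphenyl)propan-1-one | COc1ccc(CCC(=O)c2cc(OC)c(OC)c(OC)c2O)cc1OC | intermediate
7 | (E)-3-(3,4-dimethoxyphenyl)-1-(2-hydroxy-3,4,5-trimethoxyphenyl)prop-2-en-1-one (not isolated) | COc1ccc(/C=C/C(=O)c2cc(OC)c(OC)c(OC)c2O)cc1OC | intermediate
8 | rac-2-(3,4-dimethoxyphenyl)-6,7,8-trimethoxychroman-4-one (racemic, not isolated) | COc1ccc(C2CC(=O)c3cc(OC)c(OC)c(OC)c3O2)cc1OC | intermediate
9 | 2-(3,4-dimethoxyphenyl)-6,7,8-trimethoxy-4H-chromen-4-one | COc1ccc(-c2cc(=O)c3cc(OC)c(OC)c(OC)c3o2)cc1OC | target

Total step count: 4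
Longest linear sequence: 4 steps (1 → 2 → 5 → 6 → 9); quinone 3 enters at step 2.

Steps most likely to fail

Step 2. The photoacylation may stall for three reasons: the methoxy-donor-substituted quinone triplet may abstract hydrogen sluggishly, electron transfer from the dimethoxyphenyl ring may quench the excited quinone, or the radical pair may collapse at oxygen instead of carbon. The fallback builds the aryl ketone by ionic chemistry and sets out from quinone 3. Reduction with Na2S2O4 (Et2O/H2O, rt) should give 2,3-dimethoxybenzene-1,4-diol F1. Friedel–Crafts-type ring acetylation with AcOH and BF3·OEt2 (90 °C) should give 1-(2,5-dihydroxy-3,4-dimethoxyphenyl)ethan-1-one F2. Methylation of the non-chelated hydroxyl (MeI, K2CO3, acetone, rt) should give 1-(2-hydroxy-3,4,5-trimethoxyphenyl)ethan-1-one F3. Claisen–Schmidt condensation with 3,4-dimethoxybenzaldehyde (KOH, EtOH, rt) then leads to chalcone 7, where the route is rejoined. Isolated 7 is taken to 9 under the conditions of step 4 or with catalytic I2 in DMSO at 130 °C.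

Step 4. The second dehydrogenation may stop at the flavanone stage, or palladium metal may precipitate before turnover is complete. The fallback replaces the palladium enolate pathway by hydride abstraction and sets out from 6. DDQ in refluxing dioxane should remove hydride from the benzylic CH2 para to the 4'-methoxy group. The resulting cation is captured by the phenol or loses a proton, so the route is rejoined at flavanone 8, with any chalcone 7 carried along. Catalytic I2 in DMSO at 130 °C then converts both into 9.

Step 3. Alkylation may also occur at the chelated hydroxyl, or the hydroquinone may be oxidised by air under base before it is alkylated. The fallback replaces selective protection by selective deprotection and sets out from 5. Exhaustive methylation (excess Me2SO4, K2CO3, acetone, reflux) should give 1-(2,3,4,5-tetramethoxyphenyl)-3-(3,4-dimethoxyphenyl)propan-1-one F4. Chelation-directed cleavage of the methoxy group ortho to the ketone with BCl3 (CH2Cl2, −78 to 0 °C) then returns to the route at 6.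

Further compounds
F1 | step 2 | 2,3-dimethoxybenzene-1,4-diol | COc1c(O)ccc(O)c1OC
F2 | step 2 | 1-(2,5-dihydroxy-3,4-dimethoxyphenyl)ethan-1-one | CC(=O)c1cc(O)c(OC)c(OC)c1O
F3 | step 2 | 1-(2-hydroxy-3,4,5-trimethoxyphenyl)ethan-1-one | CC(=O)c1cc(OC)c(OC)c(OC)c1O
F0 | step 4 | none | none
F4 | step 3 | 1-(2,3,4,5-tetramethoxyphenyl)-3-(3,4-dimethoxyphenyl)propan-1-one | COc1ccc(CCC(=O)c2cc(OC)c(OC)c(OC)c2OC)cc1OC
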